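The 1,2-dioxolane (O1–O2–C3–C4–C5) is disconnected across C3–C4 and O1–C5 into a three-atom C3–O2–O1 peroxycarbenium ion and the C4=C5 bond of a 1,1-disubstituted alkene. This exploits the unsubstituted ring carbon C4 flanked by fully substituted C3 and C5: C4 is an open nucleophilic terminus and C5 passes through a tertiary cation. One formal (3+2) annulation under a confined chiral counteranion unites the complete (R)-configured triene side chain with an acyclic triethylsilylperoxy ketal, closes the ring and sets C3 and C5 together. The carboxyl group travels as an acetate-protected primary alcohol, freed and oxidised in the last two steps.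

Key step: step 11

Numbering: C1 is the carboxyl carbon and C2 its CH2. O1–O2–C3–C4–C5 is the dioxolane (C3 bears C2, O1 is bonded to C5). C6–C17 is the side chain (C7 bears the methyl group, C12=C13, C16=C17–Ph).
Assumption: the sense of induction of the ferrocenyl diphosphine–CuBr catalyst (step 2) and of the imidodiphosphorimidate (step 11) is matched to the drawn configuration by choice of the catalyst antipode; both antipodes are accessible.
Remark: the C3 descriptor reads R in 20 and 21 and S in 22 and 23 only because the CIP rank of the C2 arm changes; the geometry is the same throughout.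

Step 1
Reactants: 1 ethyl hept-6-enoate; 2 but-3-en-2-one
Product: 3 ethyl (E)-8-oxonon-6-enoate
Conditions: second-generation Hoveyda–Grubbs catalyst (2 mol %), 2 (3 equiv), CH2Cl2, 40 °C
Reagents that add atoms: none
Why: Olefin cross-metathesis of an unhindered terminal alkene with an electron-poor vinyl ketone favours the cross product and, under thermodynamic control, the E-enone.

Step 2
Reactants: 3 ethyl (E)-8-oxonon-6-enoate
Product: 4 ethyl (R)-6-methyl-8-oxononanoate
Conditions: MeMgBr (1.2 equiv), CuBr·SMe2 (5 mol %), (R)-1-[(SP)-2-(diphenylphosphino)ferrocenyl]ethyldicyclohexylphosphine (Josiphos, 6 mol %, or its antipode), t-BuOMe, −75 °C; aq NH4Cl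
Reagents that add atoms: methylmagnesium bromide, C[Mg]Br
Why: Copper-catalysed asymmetric conjugate addition of a Grignard reagent to an acyclic E-enone, in which the chiral diphosphine–CuBr complex delivers methyl to one enantiotopic face of C6=C7 and so sets C7 as (R), while the ethyl ester is inert at this temperature.

Step 3
Reactants: 4 ethyl (R)-6-methyl-8-oxononanoate
Product: 5 ethyl (R)-6,8-dimethylnon-8-enoate
Conditions: MePPh3Br, KOt-Bu, THF, 0 °C to rt
Reagents that add atoms: methyltriphenylphosphonium bromide, C[P+](c1ccccc1)(c1ccccc1)c1ccccc1.[Br-]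
Why: Wittig methylenation, in which the non-stabilised ylide reacts far faster with the ketone than with the ester, and C7, being β to the carbonyl, cannot epimerise.

Step 4
Reactants: 5 ethyl (R)-6,8-dimethylnon-8-enoate
Product: 6 (R)-6,8-dimethylnon-8-enal
Conditions: i-Bu2AlH (1.05 equiv), CH2Cl2, −78 °C; aq KNaC4H4O6
Reagents that add atoms: none
Why: Low-temperature partial reduction of an ester to the aldehyde with one equivalent of i-Bu2AlH is a standard transformation that leaves the isolated alkene and C7 untouched.

Step 5
Reactants: 7 5-bromopent-1-ene; 8 1-phenyl-1H-tetrazole-5-thiol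
Product: 9 5-(pent-4-en-1-ylsulfanyl)-1-phenyl-1H-tetrazole
Conditions: K2CO3, acetone, reflux
Reagents that add atoms: none
Why: SN2 S-alkylation of the soft thiolate of 8 by a primary bromide.

Step 6
Reactants: 9 5-(pent-4-en-1-ylsulfanyl)-1-phenyl-1H-tetrazole
Product: 10 5-(pent-4-en-1-ylsulfonyl)-1-phenyl-1H-tetrazole
Conditions: (NH4)6Mo7O24·4H2O (10 mol %), 30% aq H2O2, EtOH, 0 °C to rt
Reagents that add atoms: hydrogen peroxide, OO
Why: Molybdate-catalysed peroxide oxidation of a sulfide to the sulfone is much faster than epoxidation of an unactivated terminal alkene.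

Step 7
Reactants: 10 5-(pent-4-en-1-ylsulfonyl)-1-phenyl-1H-tetrazole; 11 styrene
Product: 12 1-phenyl-5-{[(4E)-5-phenylpent-4-en-1-yl]sulfonyl}-1H-tetrazole
Conditions: second-generation Grubbs catalyst (3 mol %), 11 (3 equiv), CH2Cl2, 40 °C
Reagents that add atoms: none
Why: Olefin cross-metathesis of a terminal alkene with styrene should give the conjugated E-styrene (C16=C17) under thermodynamic control.

Step 8
Reactants: 6 (R)-6,8-dimethylnon-8-enal; 12 1-phenyl-5-{[(4E)-5-phenylpent-4-en-1-yl]sulfonyl}-1H-tetrazole
Product: 13 [(1E,5E,11R)-11,13-dimethyltetradeca-1,5,13-trien-1-yl]benzene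
Conditions: KN(SiMe3)2, DME, −60 °C, then 6, −60 °C to rt
Reagents that add atoms: none
Why: Julia–Kocienski olefination, in which 1-phenyltetrazolyl sulfones with a potassium base in a coordinating solvent give mainly E-1,2-disubstituted alkenes in one operation, forms C12=C13 and leaves C7 and the other alkenes untouched.

Step 9
Reactants: 14 3-methylbut-3-en-1-yl acetate
Product: 16 3-hydroperoxy-3-methoxybutyl acetate (racemic), via carbonyl oxide 15 (not isolated)
Conditions: O3, CH2Cl2/MeOH 4:1, −78 °C; N2 purge, no reductant
Reagents that add atoms: ozone, [O-][O+]=O; methanol, CO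
Why: Ozonolysis in methanol cleaves a 1,1-disubstituted alkene to formaldehyde and the more substituted carbonyl oxide 15, which methanol traps as the hydroperoxy ketal; its stereocentre is racemic and is erased in step 11.

Step 10
Reactants: 16 3-hydroperoxy-3-methoxybutyl acetate
Product: 17 3-methoxy-3-[(triethylsilyl)peroxy]butyl acetate (racemic)
Conditions: Et3SiCl, imidazole, DMF, 0 °C
Reagents that add atoms: chlorotriethylsilane, CC[Si](Cl)(CC)CC
Why: Standard O-silylation of a hydroperoxide installs the triethylsilyl group, which is later lost cleanly as a cation equivalent when the ring closes.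

Step 11
Reactants: 13 [(1E,5E,11R)-11,13-dimethyltetradeca-1,5,13-trien-1-yl]benzene; 17 3-methoxy-3-[(triethylsilyl)peroxy]butyl acetate
Product: 20 2-{(3R,5R)-3,5-dimethyl-5-[(2R,7E,11E)-2-methyl-12-phenyldodeca-7,11-dien-1-yl]-1,2-dioxolan-3-yl}ethyl acetate, via peroxycarbenium ion 18 (not isolated), via tertiary cation 19 (not isolated)
Conditions: (S,S)-imidodiphosphorimidate Brønsted acid HX* (5 mol %; P–N–P core, each P carrying a 3,3'-bis[3,5-bis(trifluoromethyl)phenyl]-1,1'-binaphthalene-2,2'-diolate and an N–SO2CF3 group), 17 (1.1 equiv, slow addition), toluene, −78 °C; Et3N quench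
Reagents that add atoms: none
Why: Proposed new method: HX* ionises 17 (after the first turnover as Et3Si–X*, which removes the methoxy group as Et3SiOMe) to peroxycarbenium ion 18 paired with the confined chiral anion, the CH2 terminus C4 of the 1,1-disubstituted alkene of 13 attacks its carbon (C3–C4 bond) to give tertiary C5 cation 19, and the distal silylated peroxide oxygen O1 captures C5 (O1–C5 bond), releasing Et3Si+ to the anion and closing the catalytic cycle. The closest known reaction types are the SnCl4- or TiCl4-mediated (3+2) annulation of triethylsilylperoxy ketals with alkenes, which gives 1,2-dioxolanes without absolute control, and silylium-type asymmetric counteranion-directed catalysis of ketone-derived oxocarbenium ions, in which imidodiphosphorimidate anions tell CH3 from CH2R. The one ring closed is the 1,2-dioxolane, by a stepwise formal (3+2) cycloaddition in which both former alkene carbons end up in the ring (endo with respect to C4=C5) and the last event is a five-membered oxygen-to-carbocation closure. C3 is set by the anion, which leaves one face of planar 18 open; C5 is set relative to C3 in the closure, where the transition state with the CH2CH2OAc arm and the C6 chain on opposite ring faces avoids a 1,3-syn contact of the two long groups; C7 is a spectator. The step needs chemoselectivity among three C=C bonds and gets it because only C4=C5 offers an unsubstituted terminus and a tertiary cation, whereas C12=C13 and C16=C17 would have to bond through a substituted carbon to the fully substituted C3. It also needs O1 rather than the arm oxygen to end the cascade, which the electron-poor acetate secures by shutting down six-membered ether formation.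

Step 12
Reactants: 20 2-{(3R,5R)-3,5-dimethyl-5-[(2R,7E,11E)-2-methyl-12-phenyldodeca-7,11-dien-1-yl]-1,2-dioxolan-3-yl}ethyl acetate
Product: 21 2-{(3R,5R)-3,5-dimethyl-5-[(2R,7E,11E)-2-methyl-12-phenyldodeca-7,11-dien-1-yl]-1,2-dioxolan-3-yl}ethan-1-ol
Conditions: K2CO3 (0.2 equiv), MeOH, 0 °C to rt
Reagents that add atoms: none
Why: Base-catalysed transesterification of a primary acetate is safe here because the 3,3,5,5-tetrasubstituted dioxolane has no hydrogen on its C–O carbons and so cannot undergo Kornblum–DeLaMare fragmentation.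

Step 13
Reactants: 21 2-{(3R,5R)-3,5-dimethyl-5-[(2R,7E,11E)-2-methyl-12-phenyldodeca-7,11-dien-1-yl]-1,2-dioxolan-3-yl}ethan-1-ol
Product: 23 2-{(3S,5R)-3,5-dimethyl-5-[(2R,7E,11E)-2-methyl-12-phenyldodeca-7,11-dien-1-yl]-1,2-dioxolan-3-yl}acetic acid, via aldehyde 22 (not isolated)
Conditions: 2,2,6,6-tetramethylpiperidin-1-oxyl (TEMPO, 20 mol %), PhI(OAc)2 (2.4 equiv), MeCN/H2O 1:1, rt
Reagents that add atoms: water, O
Why: Oxoammonium-mediated oxidation of the primary alcohol through aldehyde 22 to the acid runs under near-neutral conditions that should spare the dialkyl peroxide and both E-alkenes, disfavour β-elimination of the peroxide from 22 and touch no stereocentre.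

Compound list
1 | ethyl hept-6-enoate | C=CCCCCC(=O)OCC | starting material
2 | but-3-en-2-one (methyl vinyl ketone) | C=CC(C)=O | starting material
3 | ethyl (E)-8-oxonon-6-enoate | CCOC(=O)CCCC/C=C/C(C)=O | intermediate
4 | ethyl (R)-6-methyl-8-oxononanoate | C[C@H](CCCCC(=O)OCC)CC(C)=O | intermediate
5 | ethyl (R)-6,8-dimethylnon-8-enoate | C[C@H](CCCCC(=O)OCC)CC(C)=C | intermediate
6 | (R)-6,8-dimethylnon-8-enal | C[C@H](CCCCC=O)CC(C)=C | intermediate
7 | 5-bromopent-1-ene | C=CCCCBr | starting material
8 | 1-phenyl-1H-tetrazole-5-thiol | Sc1nnnn1-c1ccccc1 | starting material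
9 | 5-(pent-4-en-1-ylsulfanyl)-1-phenyl-1H-tetrazole | C=CCCCSc1nnnn1-c1ccccc1 | intermediate
10 | 5-(pent-4-en-1-ylsulfonyl)-1-phenyl-1H-tetrazole | C=CCCCS(=O)(=O)c1nnnn1-c1ccccc1 | intermediate
11 | styrene | C=Cc1ccccc1 | starting material
12 | 1-phenyl-5-{[(4E)-5-phenylpent-4-en-1-yl]sulfonyl}-1H-tetrazole | O=S(=O)(CCC/C=C/c1ccccc1)c1nnnn1-c1ccccc1 | intermediate
13 | [(1E,5E,11R)-11,13-dimethyltetradeca-1,5,13-trien-1-yl]benzene | C[C@H](CCCC/C=C/CC/C=C/c1ccccc1)CC(C)=C | intermediate
14 | 3-methylbut-3-en-1-yl acetate | C=C(C)CCOC(C)=O | starting material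
15 | carbonyl oxide of 4-acetoxybutan-2-one (not isolated) | CC(=[O+][O-])CCOC(C)=O | intermediate
16 | 3-hydroperoxy-3-methoxybutyl acetate (racemic) | CC(OC)(OO)CCOC(C)=O | intermediate
17 | 3-methoxy-3-[(triethylsilyl)peroxy]butyl acetate (racemic) | CC(OC)(OO[Si](CC)(CC)CC)CCOC(C)=O | intermediate
18 | (4-acetoxybutan-2-ylidene)(triethylsilyloxy)oxonium, the peroxycarbenium ion (not isolated) | CC(=[O+]O[Si](CC)(CC)CC)CCOC(C)=O | intermediate
19 | tertiary C5 carbocation with the C3–C4 bond formed and the triethylsilylperoxy group still on C3 (not isolated) | C[C@H](CCCC/C=C/CC/C=C/c1ccccc1)C[C+](C)C[C@@](C)(CCOC(C)=O)OO[Si](CC)(CC)CC | intermediate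
20 | 2-{(3R,5R)-3,5-dimethyl-5-[(2R,7E,11E)-2-methyl-12-phenyldodeca-7,11-dien-1-yl]-1,2-dioxolan-3-yl}ethyl acetate | C[C@H](CCCC/C=C/CC/C=C/c1ccccc1)C[C@]1(C)C[C@@](C)(CCOC(C)=O)OO1 | intermediate
21 | 2-{(3R,5R)-3,5-dimethyl-5-[(2R,7E,11E)-2-methyl-12-phenyldodeca-7,11-dien-1-yl]-1,2-dioxolan-3-yl}ethan-1-ol | C[C@H](CCCC/C=C/CC/C=C/c1ccccc1)C[C@]1(C)C[C@@](C)(CCO)OO1 | intermediate
22 | 2-{(3S,5R)-3,5-dimethyl-5-[(2R,7E,11E)-2-methyl-12-phenyldodeca-7,11-dien-1-yl]-1,2-dioxolan-3-yl}acetaldehyde (not isolated) | C[C@H](CCCC/C=C/CC/C=C/c1ccccc1)C[C@]1(C)C[C@@](C)(CC=O)OO1 | intermediate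
23 | 2-{(3S,5R)-3,5-dimethyl-5-[(2R,7E,11E)-2-methyl-12-phenyldodeca-7,11-dien-1-yl]-1,2-dioxolan-3-yl}acetic acid | C[C@H](CCCC/C=C/CC/C=C/c1ccccc1)C[C@]1(C)C[C@@](C)(CC(=O)O)OO1 | target

Total step count: 13. Longest linear sequence: 8 steps (1, 2, 3, 4, 8, 11, 12, 13).

Steps most likely to fail

Step 11.
- **Risk:** The anion may discriminate poorly between the faces of the peroxycarbenium ion. The closure may show only a weak preference for the arms-trans arrangement. The tertiary cation may lose a proton, or the silyl peroxide may suffer acid-induced O–O heterolysis before C–C bond formation.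
- **Fallback:** It sets out from 13 and 17 and comes back at 21, replacing catalyst control by covalent resolution. The partners are joined with stoichiometric SnCl4 in CH2Cl2 at −78 °C, the established achiral form of the annulation. This gives the dioxolane acetate as a mixture of C3/C5 isomers F1. K2CO3 in MeOH then gives the corresponding alcohol mixture F2. Acylation with (1S)-camphanic chloride (Et3N, 4-(dimethylamino)pyridine, CH2Cl2) places a rigid chiral group close to C3, so the isomers should become separable by chromatography or crystallisation. The (3R,5R)-configured camphanate F3 is collected, and K2CO3 in MeOH releases 21.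

Step 8.
- **Risk:** E-selectivity may erode because both partners are unbranched, and the enolisable aldehyde may self-condense under the basic conditions.
- **Fallback:** It sets out from 6 and comes back at 13, building the 1,5-diene by sigmatropic rearrangement instead of olefination at C12=C13. Vinylmagnesium bromide adds to 6 to give (8R)-8,10-dimethylundeca-1,10-dien-3-ol F4; its carbinol epimers are inconsequential. Johnson–Claisen rearrangement (MeC(OEt)3, cat. EtCO2H, 140 °C) through a chair transition state gives ethyl (4E,10R)-10,12-dimethyltrideca-4,12-dienoate F5. i-Bu2AlH at −78 °C gives (4E,10R)-10,12-dimethyltrideca-4,12-dienal F6. Horner–Wadsworth–Emmons olefination with diethyl benzylphosphonate and NaH closes the E-styrene and gives 13.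

Step 2.
- **Risk:** 1,2-Addition to the ketone may compete, and enantiofacial selectivity may be incomplete with the small methyl nucleophile.
- **Fallback:** It sets out from 1 and comes back at 4, moving the stereodefining event to an acceptor that cannot suffer 1,2-addition and building the ketone afterwards. Cross-metathesis of 1 with S-ethyl prop-2-enethioate (second-generation Hoveyda–Grubbs catalyst) gives ethyl (E)-8-(ethylsulfanyl)-8-oxooct-6-enoate F7. MeMgBr with CuBr·SMe2 and the same ferrocenyl diphosphine gives ethyl (R)-8-(ethylsulfanyl)-6-methyl-8-oxooctanoate F8. Me2CuLi in Et2O at −78 °C converts the thioester selectively into methyl ketone 4.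

Further compounds
F1 | step 11 | 2-{3,5-dimethyl-5-[(2R,7E,11E)-2-methyl-12-phenyldodeca-7,11-dien-1-yl]-1,2-dioxolan-3-yl}ethyl acetate, mixture of C3/C5 isomers | C[C@H](CCCC/C=C/CC/C=C/c1ccccc1)CC1(C)CC(C)(CCOC(C)=O)OO1
F2 | step 11 | 2-{3,5-dimethyl-5-[(2R,7E,11E)-2-methyl-12-phenyldodeca-7,11-dien-1-yl]-1,2-dioxolan-3-yl}ethan-1-ol, mixture of C3/C5 isomers | C[C@H](CCCC/C=C/CC/C=C/c1ccccc1)CC1(C)CC(C)(CCO)OO1
F3 | step 11 | (1S,4R)-camphanate ester of 21 | C[C@@]12CC[C@@](C1(C)C)(OC2=O)C(=O)OCC[C@]3(C)C[C@@](C)(C[C@H](C)CCCC/C=C/CC/C=C/c4ccccc4)OO3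
F4 | step 8 | (8R)-8,10-dimethylundeca-1,10-dien-3-ol | C[C@H](CCCCC(O)C=C)CC(C)=C
F5 | step 8 | ethyl (4E,10R)-10,12-dimethyltrideca-4,12-dienoate | C[C@H](CCCC/C=C/CCC(=O)OCC)CC(C)=C
F6 | step 8 | (4E,10R)-10,12-dimethyltrideca-4,12-dienal | C[C@H](CCCC/C=C/CCC=O)CC(C)=C
F7 | step 2 | ethyl (E)-8-(ethylsulfanyl)-8-oxooct-6-enoate | CCOC(=O)CCCC/C=C/C(=O)SCC
F8 | step 2 | ethyl (R)-8-(ethylsulfanyl)-6-methyl-8-oxooctanoate | C[C@H](CCCCC(=O)OCC)CC(=O)SCC
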